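The route rests on disconnecting the two C–O bonds ortho to the diaryl ether oxygen: C1–O (the OMe) on ring A, the dibromo ring, and C6'–O (the OH) on ring B, the monobromo ring. The key step exploits exactly this feature: each of these carbons can first carry a formyl group, and the neighbouring ether oxygen then assists its exchange for oxygen. 5-Bromosalicylaldehyde 1 and 2,4-dibromo-6-fluorobenzaldehyde 2 are joined by SNAr to dialdehyde 3, which already holds all three bromines. One peracid operation converts both ArCHO units via bis(formate) 4 into diol 5. Selective methylation of the more acidic ring A phenol gives target 6.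

Key step: step 2

Remark on numbering and assumptions: ring A carries OMe at C1, bromine at C2 and C4, and the bridging oxygen at C6; ring B carries the bridging oxygen at C1', bromine at C4' and OH at C6'. The target has no stereocentre. Both starting aldehydes are assumed to be purchased.

Step 1
Reactants: 1 5-bromosalicylaldehyde; 2 2,4-dibromo-6-fluorobenzaldehyde
Product: 3 2,4-dibromo-6-(4-bromo-2-formylphenoxy)benzaldehyde
Conditions: K2CO3 (1.5 equiv), 2 (1.05 equiv), DMF, 70 °C
Reagents that add atoms: none
Why: Nucleophilic aromatic substitution (SNAr, addition–elimination): the ortho formyl group of 2 stabilises the Meisenheimer adduct at the C–F carbon, and fluoride should leave far faster than either aldehyde-activated bromide, so the phenoxide of 1 should enter only at C6 of ring A; no stereocentre is formed.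

Step 2
Reactants: 3 2,4-dibromo-6-(4-bromo-2-formylphenoxy)benzaldehyde
Product: 5 2,4-dibromo-6-(4-bromo-2-hydroxyphenoxy)phenol, via bis(formate) ester 4 (not isolated)
Conditions: mCPBA (3 equiv), CH2Cl2, rt to 40 °C; aq. Na2SO3 work-up; then HCl (cat.), MeOH, rt
Reagents that add atoms: mCPBA (3-chloroperoxybenzoic acid), OOC(=O)c1cccc(Cl)c1
Why: Baeyer–Villiger oxidation of aryl aldehydes (Dakin-type): each formyl group adds the peracid to give a Criegee adduct, the aryl carbon shifts from carbon to the peroxide oxygen as 3-chlorobenzoate leaves, and the two aryl formates are cleaved by acid-catalysed methanolysis, so the C1–O and C6'–O bonds are made with oxygen from the peracid. The closest known reaction is the peracid conversion of ortho-aryloxy- and ortho-alkoxybenzaldehydes into phenols, here required twice in one molecule. No ring is closed and no stereocentre is created. The selectivity needed is aryl over hydride migration in both adducts; on each ring the ether oxygen ortho to the migrating carbon donates a lone pair into the developing electron deficiency, and the acidic, non-basic medium disfavours the hydride shift that leads to carboxylic acids. Ring A, with two bromines and a formyl group flanked on both sides, is the slow and critical site, hence the excess peracid and gentle heating. Because both aldehydes are oxidised before any formate is cleaved and the cleavage is run in acid, no phenoxide sits next to an aldehyde-activated ring, which should exclude Smiles-type aryl transfer.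

Step 3
Reactants: 5 2,4-dibromo-6-(4-bromo-2-hydroxyphenoxy)phenol
Product: 6 5-bromo-2-(3,5-dibromo-2-methoxyphenoxy)phenol
Conditions: K2CO3 (1.0 equiv), MeI (1.05 equiv), DMF, 0 °C to rt
Reagents that add atoms: methyl iodide, CI
Why: Williamson O-methylation (SN2 of a phenoxide on MeI): with one equivalent of carbonate only a monoanion forms, and it should reside on the ring A oxygen, whose phenol is acidified by ortho and para bromine (an acidity gap that DMF widens), so methyl transfer should occur there before the ring B phenol is ionised; no stereocentre is formed.

Compound list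
1 | 5-bromosalicylaldehyde (5-bromo-2-hydroxybenzaldehyde) | O=Cc1cc(Br)ccc1O | starting material
2 | 2,4-dibromo-6-fluorobenzaldehyde | O=Cc1c(F)cc(Br)cc1Br | starting material
3 | 2,4-dibromo-6-(4-bromo-2-formylphenoxy)benzaldehyde | O=Cc1c(Br)cc(Br)cc1Oc1ccc(Br)cc1C=O | intermediate
4 | 2,4-dibromo-6-[4-bromo-2-(formyloxy)phenoxy]phenyl formate (bis(formate) ester) | O=COc1c(Br)cc(Br)cc1Oc1ccc(Br)cc1OC=O | intermediate
5 | 2,4-dibromo-6-(4-bromo-2-hydroxyphenoxy)phenol | Oc1c(Br)cc(Br)cc1Oc1ccc(Br)cc1O | intermediate
6 | 5-bromo-2-(3,5-dibromo-2-methoxyphenoxy)phenol | COc1c(Br)cc(Br)cc1Oc1ccc(Br)cc1O | target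

Total step count: 3. Longest linear sequence: 3 steps (from 1 or 2 to 6).

Steps most likely to fail

Step 2. The Criegee adduct on the electron-poor, doubly ortho-substituted ring A may shift hydride instead of aryl, which over-oxidises that formyl group to a carboxylic acid, or peracid addition to that hindered formyl group may stall. The fallback removes the hydride from the migrating choice. Setting out from 3, addition of MeMgBr (THF, −78 °C) to both formyl groups should give the bis(carbinol) 1-[2,4-dibromo-6-[4-bromo-2-(1-hydroxyethyl)phenoxy]phenyl]ethanol F1 as a mixture of diastereomers, which is of no consequence. Dess–Martin oxidation should give the diketone 1-[2-(2-acetyl-3,5-dibromophenoxy)-5-bromophenyl]ethanone F2. Baeyer–Villiger oxidation of the two aryl methyl ketones (mCPBA, TFA cat., CH2Cl2, 40 °C), in which aryl migrates in preference to methyl, should give the bis(acetate) 2-(2-acetoxy-4-bromophenoxy)-4,6-dibromophenyl acetate F3. Acid-catalysed methanolysis (HCl, MeOH) then returns to the route at 5.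

Step 3. Site selectivity between the two phenols may be lost, with methyl transfer to the ring B oxygen or to both oxygens. The fallback inverts the selection principle and blocks ring B first. Setting out from 5, the dianion (NaH, 2.1 equiv, DMF, 0 °C) should react with one equivalent of benzyl bromide at the more basic and less hindered ring B phenoxide to give 2-[2-(benzyloxy)-4-bromophenoxy]-4,6-dibromophenol F4. Methylation of the one remaining phenol (K2CO3, MeI, DMF) should give 1-[2-(benzyloxy)-4-bromophenoxy]-3,5-dibromo-2-methoxybenzene F5. Debenzylation with BCl3 and pentamethylbenzene (CH2Cl2, −78 °C) spares the aryl bromides and the methyl ether and returns to the route at 6.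

Step 1. The chelated, weakly nucleophilic salicylaldehyde phenoxide may need forcing temperature, which opens competing displacement of an aldehyde-activated bromide and aryl ether exchange at the activated ipso carbons. The fallback raises the nucleophilicity of the ring B partner instead. Setting out from 1, reduction with NaBH4 (MeOH, 0 °C) should give 4-bromo-2-(hydroxymethyl)phenol F6. Its unchelated phenoxide should displace the fluoride of 2 at lower temperature (K2CO3, DMF, rt to 50 °C) to give 2,4-dibromo-6-[4-bromo-2-(hydroxymethyl)phenoxy]benzaldehyde F7. Oxidation of the benzylic alcohol with MnO2 (CH2Cl2, rt) returns to the route at 3.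

Further compounds
F1 | step 2 | 1-[2,4-dibromo-6-[4-bromo-2-(1-hydroxyethyl)phenoxy]phenyl]ethanol (mixture of diastereomers) | CC(O)c1c(Br)cc(Br)cc1Oc1ccc(Br)cc1C(C)O
F2 | step 2 | 1-[2-(2-acetyl-3,5-dibromophenoxy)-5-bromophenyl]ethanone | CC(=O)c1c(Br)cc(Br)cc1Oc1ccc(Br)cc1C(C)=O
F3 | step 2 | 2-(2-acetoxy-4-bromophenoxy)-4,6-dibromophenyl acetate | CC(=O)Oc1c(Br)cc(Br)cc1Oc1ccc(Br)cc1OC(C)=O
F4 | step 3 | 2-[2-(benzyloxy)-4-bromophenoxy]-4,6-dibromophenol | Oc1c(Br)cc(Br)cc1Oc1ccc(Br)cc1OCc1ccccc1
F5 | step 3 | 1-[2-(benzyloxy)-4-bromophenoxy]-3,5-dibromo-2-methoxybenzene | COc1c(Br)cc(Br)cc1Oc1ccc(Br)cc1OCc1ccccc1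
F6 | step 1 | 4-bromo-2-(hydroxymethyl)phenol | OCc1cc(Br)ccc1O
F7 | step 1 | 2,4-dibromo-6-[4-bromo-2-(hydroxymethyl)phenoxy]benzaldehyde | O=Cc1c(Br)cc(Br)cc1Oc1ccc(Br)cc1CO
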